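All runs were computed for an exercise, and the scatter is random.

West and south were the flasks I had to call, from the earlier runs dusk and autumn.

all flasks: substrate 12 mM; free catalyst 0.68 mM

|  | reagent | remark | time |
|---|---|---|---|
| dusk | 7 mM | run made earlier |  |
| autumn | 12 mM | run made earlier |  |
| west | 8.40 mM |  | 1.5 h |
| south | 17.0 mM |  | 1.5 h |

- dusk (time / min: substrate / %, target / %): 4.00: 95.4, 2.5; 12.0: 88.2, 8.2; 20.0: 83.0, 15.2; 30.0: 76.5, 20.9; 50.0: 68.0, 28.1; 60.0: 64.6, 30.5
- autumn (time / min: substrate / %, target / %): 4.00: 95.6, 3.1; 12.0: 88.2, 10.7; 20.0: 80.6, 17.2; 30.0: 73.2, 25.2; 50.0: 60.7, 37.3; 60.0: 55.6, 42.4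

(scatter of a reading: 0.5 percentage points)

- part of the substrate that has reacted at the end, west
- part of the substrate that has reacted at the end, south
- what raising the concentration of reagent from its lowest to its highest value here does to the part of the substrate that has reacted (changes below 5 percentage points count as none) (it rises / it falls / no change)

One thing looked contradictory. At 12.0 min dusk and autumn both held substrate at 88.2%, though autumn had more reagent. Yet at 60.0 min dusk held 64.6% and autumn 55.6%.

So I followed one substrate molecule. It reached target after catalyst intermediate A took one reagent. The released group then stood at a fork: stay free, or take a second reagent into idle adduct. I assumed the second. That gave a reagent budget: the reagent charge over twice the substrate charge, the part of the substrate that can reach target at two reagents each. Dusk's budget was 29.2% and autumn's 50.0%. Dusk's last target reading, 30.5%, stood above its budget, while autumn's, 42.4%, lay below its own.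

West's budget was 35.0%. The catalyst can hold a further 5.67% of the substrate as catalyst intermediate A, so I reckoned 40.7% reacted. South's budget was 70.8%. Autumn's decay, 0.00978 min⁻¹, carried over 1.5 h gives 58.5%, which is below that budget, so I took it for south.

The forecast gave west 50% (45% to 55%), south 60% (56% to 64%) and for the trend it rises, on the ground “Reagent is therefore used up twice”. My west lay below its range. West gave 44.1% and south 62.0%; the trend was: it rises, by 18 percentage points.

    reagent + released group ⇌ idle adduct, settled at all times (K = 15000 M⁻¹)
    reagent + catalyst intermediate A ⇌ catalyst intermediate B (K = 230 M⁻¹, k = 2.60 M⁻¹ s⁻¹)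
    catalyst intermediate D → free catalyst + target (k = 0.220 s⁻¹)
    substrate + free catalyst → catalyst intermediate A (k = 0.330 M⁻¹ s⁻¹)
    catalyst intermediate B → released group + catalyst intermediate C (k = 0.0380 s⁻¹)
    catalyst intermediate C ⇌ catalyst intermediate D (K = 1.20, k = 0.510 s⁻¹)

At 1.50 h west's target stood at 39.3% against its budget of 35.0%, and its reagent, the limiting reagent, was down to 2.2% of its charge. The neighbouring flask was south with 4.2 mM of reagent. Its budget was 17.5%, and with the catalyst's 5.67% that reckons to 23.2% reacted. That neighbour gave 27.4% reacted, with target at 22.1% and reagent at 2.0% of its charge.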